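**Retrosynthetic overview**

1. Labels: C-a = CH carrying the side chain and bonded to C-3 of quinolone A; C-c = adjacent ring-fusion CH bonded to C-3 of quinolone B; C-b = ring-fusion CH–O next to CMe2. The isobutenyl group comes from a C-a aldehyde (Wittig), itself from a C-a styryl group (oxidative cleavage) carried as a robust stand-in.
2. The pyran ring of unit A is opened at the O–C-4(A) bond: alkoxide displaces an enol triflate, and the C-b alcohol comes from reduction of a C-b ketone.
3. Key disconnection C-3(A)–C-a: catalytic asymmetric intermolecular Michael addition of 4-hydroxy-1-methylquinolin-2(1H)-one to a dienone built on unit B.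
4. The dienone comes from aldol condensation of pyranoquinoline-3,5-dione 6 with cinnamaldehyde; 6 comes from N-methylflindersine (epoxidation, Meinwald rearrangement), made from the same hydroxyquinolone and prenal.
5. Ring order: pyran ring of unit B first (step 1), pyran ring of unit A last (step 8); both quinolone bicycles are bought.

Assumption: the (8S,9S)-squaramide in step 5 is taken to give the C-a configuration drawn (to be confirmed on 11 or 14); if it gives the opposite sense, its quinidine-derived pseudo-enantiomer is used with no other change.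

**Route**

Step 1
Reactants: 1 4-hydroxy-1-methylquinolin-2(1H)-one; 2 3-methylbut-2-enal
Product: 4 N-methylflindersine (2,2,6-trimethyl-2H-pyrano[3,2-c]quinolin-5(6H)-one), via Knoevenagel 1-oxatriene 3 (not isolated)
Conditions: ethylenediammonium diacetate (10 mol %), toluene, 100 °C, 12 h
Reagents that add atoms: none
Why: Knoevenagel condensation at C-3 of the vinylogous acid followed by oxa-6π electrocyclisation of the 1-oxatriene is the standard entry to 2,2-dimethylpyrano[3,2-c]quinolinones; no stereocentre is formed.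

Step 2
Reactants: 4 N-methylflindersine
Product: 5 racemic 3,4-epoxy-2,2,6-trimethyl-3,4-dihydro-2H-pyrano[3,2-c]quinolin-5(6H)-one
Conditions: dimethyldioxirane (0.07 M in acetone, 1.2 equiv), CH2Cl2, 0 °C, 1 h; evaporate, use crude
Reagents that add atoms: dimethyldioxirane, CC1(C)OO1
Why: Electrophilic epoxidation of the electron-rich C3=C4 alkene under neutral conditions spares the acid-labile epoxide; it is racemic, which does not matter because both centres are erased in step 3.

Step 3
Reactants: 5 racemic epoxide
Product: 6 2,2,6-trimethyl-2H-pyrano[3,2-c]quinoline-3,5(4H,6H)-dione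
Conditions: BF3·OEt2 (10 mol %), CH2Cl2, −40 → 0 °C
Reagents that add atoms: none
Why: Meinwald rearrangement: Lewis-acid opening at C-4 gives the cation stabilised by the enol-ether oxygen, and a 1,2-hydride shift from C-3 gives the 3-ketone (chromene oxide to chroman-3-one type).

Step 4
Reactants: 6 pyranoquinoline-3,5-dione; 7 (E)-cinnamaldehyde
Product: 9 (4Z)-2,2,6-trimethyl-4-[(2E)-3-phenylprop-2-en-1-ylidene]-2H-pyrano[3,2-c]quinoline-3,5(4H,6H)-dione, via aldol adduct 8 (not isolated)
Conditions: piperidine (20 mol %), AcOH (20 mol %), toluene, 4 Å molecular sieves, 50 °C, N2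
Reagents that add atoms: none
Why: Crossed aldol (Claisen–Schmidt type) condensation: 6 can enolise only toward the doubly activated C-4 methylene and cinnamaldehyde cannot enolise, so one dienone forms after E1cB dehydration, with the chain expected to turn toward the ketone (Z) and away from the lactam carbonyl.

Step 5
Reactants: 9 dienone; 1 4-hydroxy-1-methylquinolin-2(1H)-one (1.2 equiv)
Product: 11 cyclic hemiketal of 10 (O-4 of quinolone A bonded to C-b which also bears OH; C-a R; C-c S; both C-b epimers), via open-chain Michael adduct 10 (not isolated)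
Conditions: 3-{[3,5-bis(trifluoromethyl)phenyl]amino}-4-{[(8S,9S)-6′-methoxycinchonan-9-yl]amino}cyclobut-3-ene-1,2-dione (10 mol %), CH2Cl2/THF 4:1, 0 °C → rt, 48 h; recrystallise
Reagents that add atoms: none
Why: Intermolecular Michael addition (1,4; the 1,6 site is the hindered benzylic terminus) of C-3 of 1 to the β-carbon of 9 under bifunctional squaramide–tertiary amine catalysis forms the key C-3(A)–C-a bond and sets C-a by catalyst control, while the enolisable C-c equilibrates under the amine so that the adduct rests as the hemiketal with styryl trans to quinolone B (cis to H-c).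

Step 6
Reactants: 11 hemiketal (in equilibrium with its open keto form 10, which is the species reduced)
Product: 12 4-hydroxy-3-{(1R,2E)-1-[(3S,4S)-3-hydroxy-2,2,6-trimethyl-5-oxo-3,4,5,6-tetrahydro-2H-pyrano[3,2-c]quinolin-4-yl]-3-phenylprop-2-en-1-yl}-1-methylquinolin-2(1H)-one
Conditions: NaBH4 (3 equiv), THF/MeOH 10:1, −40 → 0 °C; aqueous NH4Cl
Reagents that add atoms: none
Why: Borohydride reduction of the ketone: the C-4 substituent of unit B sits pseudo-axial (peri strain with the lactam C=O), so hydride enters anti to it (Felkin–Anh type) and sets C-b as the cis-3-hydroxy-4-alkyl alcohol, while the cold, weakly basic medium leaves C-c untouched.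

Step 7
Reactants: 12 enol alcohol
Product: 13 3-{(1R,2E)-1-[(3S,4S)-3-hydroxy-2,2,6-trimethyl-5-oxo-3,4,5,6-tetrahydro-2H-pyrano[3,2-c]quinolin-4-yl]-3-phenylprop-2-en-1-yl}-1-methyl-2-oxo-1,2-dihydroquinolin-4-yl trifluoromethanesulfonate
Conditions: PhNTf2 (1.1 equiv), Et3N (2 equiv), CH2Cl2, 0 °C → rt
Reagents that add atoms: N-phenylbis(trifluoromethanesulfonimide), O=S(=O)(N(c1ccccc1)S(=O)(=O)C(F)(F)F)C(F)(F)F
Why: Selective O-sulfonylation of the acidic 4-hydroxyquinolone enol (pKa about 6) as its ammonium enolate; the hindered neutral secondary alcohol does not react with the mild triflimide.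

Step 8
Reactants: 13 enol triflate
Product: 14 cis-fused bis(pyranoquinolinone) with (E)-2-phenylethenyl at C-a (C-a R, C-b S, C-c S; the target skeleton with styryl in place of isobutenyl)
Conditions: Cs2CO3 (2 equiv), MeCN (0.01 M), 50 °C; chromatography and recrystallisation to a single diastereomer
Reagents that add atoms: none
Why: Intramolecular addition–elimination (SNAr-type vinylogous acyl substitution) of the C-b alkoxide at C-4 of the quinolone triflate closes the six-membered pyran ring without touching the C-b–O bond, so the cis relationship set in step 6 becomes the cis ring fusion.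

Step 9
Reactants: 14 styryl compound (single diastereomer)
Product: 16 aldehyde with the skeleton of 14 bearing CHO at C-a (C-a R; C-b S; C-c S), via vicinal diol 15 (not isolated)
Conditions: OsO4 (2 mol %), NaIO4 (4 equiv), 2,6-lutidine (2 equiv), 1,4-dioxane/H2O 3:1, rt
Reagents that add atoms: osmium tetroxide, O=[Os](=O)(=O)=O (transfers the oxygen; regenerated by sodium periodate, [Na+].[O-]I(=O)(=O)=O)
Why: Lemieux–Johnson oxidative cleavage acts only on the styryl alkene (the tetrasubstituted push–pull C3=C4 bonds of the quinolones are inert), and C-a keeps its configuration, with the formyl group on the convex face, which is also the expected thermodynamic epimer.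

Step 10
Reactants: 16 aldehyde
Product: 18 target CNP0107253.2 (C-a R; C-b S; C-c S; 2-methylprop-1-en-1-yl at C-a), via oxaphosphetane 17 (not isolated)
Conditions: isopropyltriphenylphosphonium iodide (2 equiv), n-BuLi (1.9 equiv), THF, 0 °C; add 16 at −78 °C, warm to rt
Reagents that add atoms: isopropyltriphenylphosphonium iodide, CC(C)[P+](c1ccccc1)(c1ccccc1)c1ccccc1.[I-]
Why: Wittig olefination with the non-stabilised isopropylidene ylide gives the trisubstituted alkene with no E/Z issue, and the low-temperature addition limits enolisation of the α-branched aldehyde.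

**Compound list**

1 | 4-hydroxy-1-methylquinolin-2(1H)-one | Cn1c(=O)cc(O)c2ccccc12 | starting material
2 | 3-methylbut-2-enal (prenal) | CC(C)=CC=O | starting material
3 | 1-methyl-3-(3-methylbut-2-en-1-ylidene)quinoline-2,4(1H,3H)-dione (1-oxatriene, not isolated) | CC(C)=CC=C1C(=O)c2ccccc2N(C)C1=O | intermediate
4 | N-methylflindersine, 2,2,6-trimethyl-2H-pyrano[3,2-c]quinolin-5(6H)-one | CC1(C)C=Cc2c(O1)c1ccccc1n(C)c2=O | intermediate
5 | racemic 3,4-epoxy-2,2,6-trimethyl-3,4-dihydro-2H-pyrano[3,2-c]quinolin-5(6H)-one | CC1(C)Oc2c(C3OC13)c(=O)n(C)c1ccccc21 | intermediate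
6 | 2,2,6-trimethyl-2H-pyrano[3,2-c]quinoline-3,5(4H,6H)-dione | CC1(C)Oc2c(CC1=O)c(=O)n(C)c1ccccc21 | intermediate
7 | (E)-cinnamaldehyde | O=C/C=C/c1ccccc1 | starting material
8 | 4-[(2E)-1-hydroxy-3-phenylprop-2-en-1-yl]-2,2,6-trimethyl-2H-pyrano[3,2-c]quinoline-3,5(4H,6H)-dione (diastereomer mixture, not isolated) | CC1(C)Oc2c(C(C(O)/C=C/c3ccccc3)C1=O)c(=O)n(C)c1ccccc21 | intermediate
9 | (4Z)-2,2,6-trimethyl-4-[(2E)-3-phenylprop-2-en-1-ylidene]-2H-pyrano[3,2-c]quinoline-3,5(4H,6H)-dione | CC1(C)Oc2c(/C(=C/C=C/c3ccccc3)C1=O)c(=O)n(C)c1ccccc21 | intermediate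
10 | 4-hydroxy-1-methyl-3-{(1R,2E)-3-phenyl-1-[(4S)-2,2,6-trimethyl-3,5-dioxo-3,4,5,6-tetrahydro-2H-pyrano[3,2-c]quinolin-4-yl]prop-2-en-1-yl}quinolin-2(1H)-one (open-chain Michael adduct, not isolated) | c1ccccc1/C=C/[C@@H](c1c(O)c2ccccc2n(C)c1=O)[C@@H]1C(=O)C(C)(C)Oc2c1c(=O)n(C)c1ccccc21 | intermediate
11 | cyclic hemiketal of 10: O-4 of quinolone A bonded to C-b, which also bears OH (C-a R, C-c S, both C-b epimers) | c1ccccc1/C=C/[C@H]1c2c(c3ccccc3n(C)c2=O)OC2(O)[C@@H]1c1c(c3ccccc3n(C)c1=O)OC2(C)C | intermediate
12 | 4-hydroxy-3-{(1R,2E)-1-[(3S,4S)-3-hydroxy-2,2,6-trimethyl-5-oxo-3,4,5,6-tetrahydro-2H-pyrano[3,2-c]quinolin-4-yl]-3-phenylprop-2-en-1-yl}-1-methylquinolin-2(1H)-one | c1ccccc1/C=C/[C@@H](c1c(O)c2ccccc2n(C)c1=O)[C@@H]1[C@H](O)C(C)(C)Oc2c1c(=O)n(C)c1ccccc21 | intermediate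
13 | 4-O-triflate of 12 (quinolone A enol sulfonylated; C-a R, C-b S, C-c S) | c1ccccc1/C=C/[C@@H](c1c(OS(=O)(=O)C(F)(F)F)c2ccccc2n(C)c1=O)[C@@H]1[C@H](O)C(C)(C)Oc2c1c(=O)n(C)c1ccccc21 | intermediate
14 | cis-fused bis(pyrano[3,2-c]quinolin-5-one) with (E)-2-phenylethenyl at C-a (C-a R, C-b S, C-c S) | c1ccccc1/C=C/[C@H]1c2c(c3ccccc3n(C)c2=O)O[C@H]2[C@@H]1c1c(c3ccccc3n(C)c1=O)OC2(C)C | intermediate
15 | 1,2-dihydroxy-2-phenylethyl analogue of 14 at C-a (diol from syn-dihydroxylation, mixture at the two carbinol carbons, not isolated) | OC(c1ccccc1)C(O)[C@H]1c2c(c3ccccc3n(C)c2=O)O[C@H]2[C@@H]1c1c(c3ccccc3n(C)c1=O)OC2(C)C | intermediate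
16 | C-a carbaldehyde of the cis-fused bis(pyranoquinolinone) (C-a R, C-b S, C-c S) | O=C[C@H]1c2c(c3ccccc3n(C)c2=O)O[C@H]2[C@@H]1c1c(c3ccccc3n(C)c1=O)OC2(C)C | intermediate
17 | 1,2-oxaphosphetane from 16 and the isopropylidene ylide (4,4-dimethyl-2,2,2-triphenyl ring, C-3 bonded to C-a; not isolated) | CC1(C)C(OP1(c2ccccc2)(c2ccccc2)c2ccccc2)[C@H]3c4c(c5ccccc5n(C)c4=O)O[C@H]6[C@@H]3c3c(c5ccccc5n(C)c3=O)OC6(C)C | intermediate
18 | CNP0107253.2: cis-fused bis(pyrano[3,2-c]quinolin-5-one) with 2-methylprop-1-en-1-yl at C-a (C-a R, C-b S, C-c S) | CC(C)=C[C@H]1c2c(c3ccccc3n(C)c2=O)O[C@H]2[C@@H]1c1c(c3ccccc3n(C)c1=O)OC2(C)C | target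

**Step count and risks**

Total steps: 10. Longest linear sequence: 10 (1 → 4 → 5 → 6 → 9 → 11 → 12 → 13 → 14 → 16 → 18).

The three steps most likely to fail are 5, 8 and 10.

Step 5 (asymmetric Michael addition). The enantioselectivity and the C-a/C-c diastereoselectivity on this hindered dienone are untested. If they are poor, the union is run without asymmetric induction and the enantiomers are separated through a salt. Setting out from 9 and 1, 1,4-diazabicyclo[2.2.2]octane (20 mol %, CH2Cl2, rt) gives racemic hemiketal F1. Its ring-opened enol is a vinylogous acid, so the appropriate cinchona pseudo-enantiomer (quinidine or quinine, 1 equiv, acetone) and fractional crystallisation give the enolate salt F2 of the required enantiomer, the way warfarin is classically resolved. Partition between 1 M HCl and EtOAc returns enantiopure 11, where the route is rejoined.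

Step 8 (ring closure). The alkoxide may attack sulfur (triflyl transfer) or the hindered C-4 attack may be slow.

Step 10 (Wittig). The basic, hindered ylide may enolise the α-branched, α-heteroaryl aldehyde instead of adding to it. The aldehyde is then avoided altogether. Setting out from 14, cross-metathesis with 2-methyl-2-butene (as solvent) and second-generation Grubbs catalyst (10 mol %, 40 °C, sealed tube) exchanges the styryl terminus for isopropylidene and gives 18 directly, rejoining the route at the target (new compounds: none F0).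

**Further compounds**

F1 | step 5 | racemic hemiketal (racemate of 11, relative configuration as in 11) | c1ccccc1/C=C/C1c2c(c3ccccc3n(C)c2=O)OC2(O)C1c1c(c3ccccc3n(C)c1=O)OC2(C)C
F2 | step 5 | quinidinium or quininium salt of the ring-opened enolate of 10 (C-a R, C-c S; configuration of the alkaloid not drawn) | c1ccccc1/C=C/[C@@H](c1c([O-])c2ccccc2n(C)c1=O)[C@@H]1C(=O)C(C)(C)Oc2c1c(=O)n(C)c1ccccc21.C=CC1C[NH+]2CCC1CC2C(c1ccnc2ccc(OC)cc12)O
F0 | step 10 | none | none
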